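In a one-step world every mole of Xa you charge ends as a mole of Xp, and [Xp] climbs to the charge on one time constant. So keep the books on Xa, the limiting reagent, and see whether this closed flask honours them.

| flask | Xa | Xp | time |
|---|---|---|---|
| north | 1.00 M |  |  |
| west | 1.00 M | 0.300 M |  |
| south-east | 1.50 M |  |  |
| south | 0.400 M |  | 7.4 min |

| run | time / min | [Xp] / M |
|---|---|---|
| north run | 0.93 | 0.117 |
| north run | 1.9 | 0.220 |
| north run | 2.8 | 0.285 |
| north run | 3.7 | 0.340 |
| north run | 4.6 | 0.370 |
| north run | 5.5 | 0.399 |
| north run | 6.5 | 0.410 |
| north run | 7.4 | 0.424 |
| west run | 0.93 | 0.439 |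
| west run | 1.9 | 0.568 |
| west run | 2.8 | 0.630 |
| west run | 3.7 | 0.687 |
| west run | 4.6 | 0.729 |
| west run | 5.5 | 0.745 |
| west run | 6.5 | 0.773 |
| west run | 7.4 | 0.781 |
| south-east run | 0.93 | 0.200 |
| south-east run | 1.9 | 0.347 |
| south-east run | 2.8 | 0.464 |
| south-east run | 3.7 | 0.579 |
| south-east run | 4.6 | 0.618 |
| south-east run | 5.5 | 0.677 |
| south-east run | 6.5 | 0.711 |
| south-east run | 7.4 | 0.738 |

(scatter of a reading: 0.01 M)

- Overall: Xa -> Xp.
- Constant volume, constant temperature.
- The analysis sees a species whether free or bound.
- An order is taken over about fifteen percent of the charge, up and down.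

* apparent order in [Xa] of the starting rate, round the charge of the north run (the rate where two percent of its Xa have turned into Xp) (one fixed amount of Xp, the same in the runs compared)
* Xp in the south run at 7.4 min, as a share of the Xa charged

Take the north run at its last reading: of 1.00 M charged, 0.424 M is booked as Xp and 0.576 M is not. If that balance were still feeding Xp in a first-order way, the rate would have fallen only to 57.6% of its early value. But the early rate reads 0.126 M min⁻¹ and the rate after 4.6 min reads 0.0193 M min⁻¹, just 15.3% of it, far less than that. So I open a second account, for Xa that may have left the road to Xp. Added Xp does not stop the making: the west run gains 0.481 M, more than the north run.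

The two accounts are compared by their odds: Xp made per mole of charge not booked as Xp. At 7.4 min these read 0.736 in the north run and 0.969 in the south-east run. A share is walled in at zero and at the whole charge, but the logarithm of the odds is not, so I join the two runs with a straight line in logs. Its slope s, the rise of ln(odds) per unit of ln(charge), is 0.677. My reckoning for the south run is then odds of 0.396, a share of 28.4%.

The forecast gives an order of 1.25, and for the south run a share of 31% on the ground that “conversion falls as the charge falls”. Its share is higher than mine by 2.6 percentage points.

The flask gives an order of 1.2 and a south share of 27.3%.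

    2 Xa ⇌ Xa2, settled at all times (8.320 L mol⁻¹)
    Xa2 → Xp + Xa (0.3600 min⁻¹)
    Xa → X (0.6660 min⁻¹)
    Xa + Xp → 2 Xp (0.4332 L mol⁻¹ min⁻¹)

The south run's odds are 0.376, where the slope s gave 0.396. The loss of Xa to X is the main reason for that low share, and it costs the south run 36 points. The proof is the same south run without that loss, which reaches 63.3%, odds of 1.73, or 4.36 times what the line through the leaking runs gives.

All runs were generated by integration with made-up constants, and the scatter is random.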